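Assumption: the target is the (2S)-enantiomer, (2S)-2-(3,4-dimethoxyphenyl)-5,7,8-trimethoxychroman-4-one (C2 = S as read from the SMILES); compounds 1, 5 and 6 are bought. The key step (step 6) is a proposed, unprecedented one-flask sequence and has not been run.

**Retrosynthetic overview**
1. Target 12 comes from the 7-phenol 11 by O-methylation.
2. 11 comes from β-hydroxy chloro-ynone 4 and the trioxygenated diene 8 in one flask: oxa-Michael closure gives ring C (6-chloro-dihydropyranone 9), then a [4+2] benzannulation on 9 gives ring A.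
3. C4a and C8a come from the alkyne carbons of 4; C5–C8 and their three oxygens come from diene 8.
4. 4 comes from Weinreb amide 3 and LiC≡CCl; 3 from (S)-β-hydroxy ester 2; 2 from β-keto ester 1 by asymmetric hydrogenation, which sets C2.
5. 8 comes from methoxyacetyl chloride 5 and ketene dimethyl acetal 6 via enone 7. Ring order: B bought, then C, then A (C and A in the same operation).

**Route**

Step 1
Reactants: 1 ethyl 3-(3,4-dimethoxyphenyl)-3-oxopropanoate
Product: 2 ethyl (S)-3-(3,4-dimethoxyphenyl)-3-hydroxypropanoate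
Conditions: H2 (10 atm), [RuCl(p-cymene)((R)-BINAP)]Cl (0.5 mol%), EtOH, 60 °C
Reagents that add atoms: none
Why: Noyori asymmetric hydrogenation of a β-keto ester; the (R)-BINAP–Ru catalyst reduces one face of the chelated ketone and sets the (S)-carbinol (future C2), in the sense recalled for ethyl benzoylacetate (to be confirmed by chiral HPLC).

Step 2
Reactants: 2 ethyl (S)-3-(3,4-dimethoxyphenyl)-3-hydroxypropanoate
Product: 3 (S)-3-(3,4-dimethoxyphenyl)-3-hydroxy-N-methoxy-N-methylpropanamide
Conditions: MeNH(OMe)·HCl (1.5 equiv), i-PrMgCl (4 equiv), THF, −20 → 0 °C; aq. NH4Cl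
Reagents that add atoms: N,O-dimethylhydroxylamine hydrochloride, CNOC.Cl
Why: Weinreb amide formation by direct aminolysis of the ester with the magnesium amide; the carbinol centre is not touched.

Step 3
Reactants: 3 (S)-3-(3,4-dimethoxyphenyl)-3-hydroxy-N-methoxy-N-methylpropanamide
Product: 4 (S)-1-chloro-5-(3,4-dimethoxyphenyl)-5-hydroxypent-1-yn-3-one
Conditions: i-PrMgCl (1.0 equiv), THF, −40 °C; LiC≡CCl (1.6 equiv, from (Z)-ClCH=CHCl + 2 MeLi, Et2O, 0 °C), −78 → −40 °C; inverse quench into cold 1 M HCl; used crude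
Reagents that add atoms: lithium chloroacetylide, [Li]C#CCl (made in the flask from (Z)-1,2-dichloroethene, Cl/C=C\Cl, and methyllithium)
Why: Weinreb ketone synthesis; the acetylide adds once to give a chelated tetrahedral intermediate that releases the ynone only on the acidic inverse quench, which also protonates the liberated amine so it cannot add to the chloro-ynone.

Step 4
Reactants: 5 methoxyacetyl chloride; 6 1,1-dimethoxyethene (ketene dimethyl acetal, 2.1 equiv)
Product: 7 1,4,4-trimethoxybut-3-en-2-one
Conditions: Et2O, 0 °C → rt; distil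
Reagents that add atoms: none
Why: C-acylation of a ketene acetal by an acid chloride (McElvain-type acylation) gives the β,β-dimethoxy enone; the second equivalent of 6 takes up the HCl.

Step 5
Reactants: 7 1,4,4-trimethoxybut-3-en-2-one
Product: 8 trimethyl[(1,4,4-trimethoxybuta-1,3-dien-2-yl)oxy]silane (1,1,4-trimethoxy-3-trimethylsilyloxybuta-1,3-diene; enol-ether geometry not important)
Conditions: LDA (1.05 equiv), THF, −78 °C; TMSCl; pentane, filter, distil
Reagents that add atoms: chlorotrimethylsilane, C[Si](C)(C)Cl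
Why: Kinetic enolisation at the only enolisable position (the CH2OMe) and O-silylation gives a Danishefsky–Brassard-type 1,1-dialkoxy-3-silyloxy diene.

Step 6
Reactants: 4 (S)-1-chloro-5-(3,4-dimethoxyphenyl)-5-hydroxypent-1-yn-3-one; 8 trimethyl[(1,4,4-trimethoxybuta-1,3-dien-2-yl)oxy]silane (1.5 equiv)
Product: 11 (S)-2-(3,4-dimethoxyphenyl)-7-hydroxy-5,8-dimethoxychroman-4-one, via chloropyranone 9 (not isolated), via dimethoxyvinyl-ketone pyranone 10 (not isolated)
Conditions: Et3N (10 mol%), CH2Cl2, 0 °C; then 8, −20 °C → rt; 40 °C; aq. NaHCO3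
Reagents that add atoms: none
Why: Proposed new method: catalytic base triggers 6-endo-dig oxa-Michael cyclisation of the β-hydroxy chloro-ynone to the vinylogous acyl chloride 9 (ring C; the carbinol C–O bond is kept, so C2 stays S); the nucleophilic CH(OMe) terminus of 8 then replaces chloride at C8a by addition–elimination (TMSCl lost) to give 10, whose enol-ether carbon C4a closes onto the dimethoxyvinyl carbon C5 with loss of MeOH and tautomerises to the phenol (ring A), a concerted [4+2] on 9 leading to the same product; the closest known chemistry is the Brassard-type regiospecific annulation of vinylketene acetals with halo-enones and haloquinones, together with the cyclisation of β-hydroxy ynones to 2,3-dihydro-4H-pyran-4-ones.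

Step 7
Reactants: 11 (S)-2-(3,4-dimethoxyphenyl)-7-hydroxy-5,8-dimethoxychroman-4-one
Product: 12 (S)-2-(3,4-dimethoxyphenyl)-5,7,8-trimethoxychroman-4-one (target)
Conditions: TMSCHN2 (2 equiv), MeOH–toluene (1:4), 0 °C → rt
Reagents that add atoms: (trimethylsilyl)diazomethane, C[Si](C)(C)C=[N+]=[N-]
Why: O-methylation of the acidic 7-phenol (para to the C4 carbonyl) without base, so no retro-oxa-Michael ring opening can scramble C2.

**Compound list**
1 | ethyl 3-(3,4-dimethoxyphenyl)-3-oxopropanoate | CCOC(=O)CC(=O)c1ccc(OC)c(OC)c1 | starting material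
2 | ethyl (S)-3-(3,4-dimethoxyphenyl)-3-hydroxypropanoate | CCOC(=O)C[C@H](O)c1ccc(OC)c(OC)c1 | intermediate
3 | (S)-3-(3,4-dimethoxyphenyl)-3-hydroxy-N-methoxy-N-methylpropanamide | CON(C)C(=O)C[C@H](O)c1ccc(OC)c(OC)c1 | intermediate
4 | (S)-1-chloro-5-(3,4-dimethoxyphenyl)-5-hydroxypent-1-yn-3-one | ClC#CC(=O)C[C@H](O)c1ccc(OC)c(OC)c1 | intermediate
5 | methoxyacetyl chloride | COCC(Cl)=O | starting material
6 | 1,1-dimethoxyethene | C=C(OC)OC | starting material
7 | 1,4,4-trimethoxybut-3-en-2-one | COCC(=O)C=C(OC)OC | intermediate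
8 | trimethyl[(1,4,4-trimethoxybuta-1,3-dien-2-yl)oxy]silane | COC=C(O[Si](C)(C)C)C=C(OC)OC | intermediate
9 | (S)-6-chloro-2-(3,4-dimethoxyphenyl)-2,3-dihydro-4H-pyran-4-one | COc1ccc([C@@H]2CC(=O)C=C(Cl)O2)cc1OC | intermediate (not isolated)
10 | (2S)-2-(3,4-dimethoxyphenyl)-6-(1,4,4-trimethoxy-2-oxobut-3-en-1-yl)-2,3-dihydro-4H-pyran-4-one (both side-chain epimers) | COc1ccc([C@@H]2CC(=O)C=C(C(OC)C(=O)C=C(OC)OC)O2)cc1OC | intermediate (not isolated)
11 | (S)-2-(3,4-dimethoxyphenyl)-7-hydroxy-5,8-dimethoxychroman-4-one | COc1ccc([C@@H]2CC(=O)c3c(OC)cc(O)c(OC)c3O2)cc1OC | intermediate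
12 | (S)-2-(3,4-dimethoxyphenyl)-5,7,8-trimethoxychroman-4-one | COc1ccc([C@@H]2CC(=O)c3c(OC)cc(OC)c(OC)c3O2)cc1OC | target

**Totals**
Total step count: 7. Longest linear sequence: 5 (steps 1, 2, 3, 6, 7); the diene branch (steps 4, 5) joins at step 6.

**Three steps most likely to fail**

Step 6 (the double ring formation). Risks are hydrolysis of 9, cycloaddition of 8 to uncyclised 4, and a slow ring closure at C4a. The fallback sets out from 4 and comes back at 12. It builds ring A first and closes ring C by catalysis. Heating 4 with 8 (2.5 equiv, toluene, 60 °C, no base) gives a Diels–Alder reaction at the ynone, with the CH(OMe) terminus of the diene bonding to the chlorine-bearing carbon. Loss of methanol and a dilute-acid work-up then give (S)-1-(2-chloro-4-hydroxy-3,6-dimethoxyphenyl)-3-(3,4-dimethoxyphenyl)-3-hydroxypropan-1-one F1. TMSCHN2 methylates the phenol to (S)-1-(2-chloro-3,4,6-trimethoxyphenyl)-3-(3,4-dimethoxyphenyl)-3-hydroxypropan-1-one F2. A palladium-catalysed intramolecular aryl etherification of the secondary alcohol (Pd(OAc)2, 2-(di-tert-butylphosphino)-1,1'-binaphthyl, Cs2CO3, toluene, 70 °C) closes ring C with retention at the carbinol and gives 12.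

Step 3 (chloro-ynone 4). Risks are addition of the liberated amine to the chloro-ynone, premature cyclisation and hydrolysis, and retro-aldol. The fallback sets out from 3 and comes back at 4. It masks the hydroxyl and puts the chlorine on after the C–C bond is made. TESCl and imidazole give (S)-3-(3,4-dimethoxyphenyl)-N-methoxy-N-methyl-3-[(triethylsilyl)oxy]propanamide F3. Ethynylmagnesium bromide gives (S)-5-(3,4-dimethoxyphenyl)-5-[(triethylsilyl)oxy]pent-1-yn-3-one F4. NCS with catalytic AgOAc in acetone chlorinates the terminal alkyne to (S)-1-chloro-5-(3,4-dimethoxyphenyl)-5-[(triethylsilyl)oxy]pent-1-yn-3-one F5. HF·pyridine in THF at 0 °C removes the silyl group to give 4.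

Step 5 (silyl diene 8). Risks are hydrolytic loss of 8 on isolation and attack of the amide base on the ketene acetal. The fallback sets out from 7 and comes back at 10. It gives up the silyl diene for an anionic two-stage sequence. LiHMDS (THF, −78 °C) converts 7 into lithium 1,4,4-trimethoxybuta-1,3-dien-2-olate F6. F6 is added to a solution of 9 (made from 4 with catalytic Et3N as in step 6), and vinylic substitution of chloride gives 10. Camphorsulfonic acid in CH2Cl2 then closes ring A to 11 as in the route.

**Further compounds**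
F1 | step 6 | (S)-1-(2-chloro-4-hydroxy-3,6-dimethoxyphenyl)-3-(3,4-dimethoxyphenyl)-3-hydroxypropan-1-one | COc1ccc([C@@H](O)CC(=O)c2c(OC)cc(O)c(OC)c2Cl)cc1OC
F2 | step 6 | (S)-1-(2-chloro-3,4,6-trimethoxyphenyl)-3-(3,4-dimethoxyphenyl)-3-hydroxypropan-1-one | COc1ccc([C@@H](O)CC(=O)c2c(OC)cc(OC)c(OC)c2Cl)cc1OC
F3 | step 3 | (S)-3-(3,4-dimethoxyphenyl)-N-methoxy-N-methyl-3-[(triethylsilyl)oxy]propanamide | CON(C)C(=O)C[C@H](O[Si](CC)(CC)CC)c1ccc(OC)c(OC)c1
F4 | step 3 | (S)-5-(3,4-dimethoxyphenyl)-5-[(triethylsilyl)oxy]pent-1-yn-3-one | C#CC(=O)C[C@H](O[Si](CC)(CC)CC)c1ccc(OC)c(OC)c1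
F5 | step 3 | (S)-1-chloro-5-(3,4-dimethoxyphenyl)-5-[(triethylsilyl)oxy]pent-1-yn-3-one | ClC#CC(=O)C[C@H](O[Si](CC)(CC)CC)c1ccc(OC)c(OC)c1
F6 | step 5 | lithium 1,4,4-trimethoxybuta-1,3-dien-2-olate | [Li+].[O-]C(=COC)C=C(OC)OC
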